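**Retrosynthetic overview**
1. Target ⇐ its hexabenzyl ether, by one final hydrogenolysis.
2. Rings C and F are both cut at O1–C2 and C3–C4: a double inverse-demand [4+2] of a latent bis(o-quinone methide), which already holds rings A and D and the C4–C6′ bond, with two molecules of an (E)-β-formyloxystyrene (ring B or E plus C2 and C3). One chiral Brønsted acid sets all five stereocentres.
3. Ring order: rings A, B, D and E are bought as benzene rings; ring C closes first (benzhydrol-derived quinone methide), ring F second (quinone methide released from an acetonide), in the same flask.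
4. Bis(quinone methide) precursor ⇐ aryllithium of a brominated salicyl alcohol acetonide + 4-(benzyloxy)-2-hydroxybenzaldehyde; both aryl units come from this one aldehyde.
5. Enol formate ⇐ Baeyer–Villiger oxidation of the cinnamaldehyde ⇐ Wittig reaction of 3,4-bis(benzyloxy)benzaldehyde.

Assumption: 1, 8 and 9 are taken as catalogue chemicals; flavan numbering is used, unprimed for the upper unit (rings A, C, B) and primed for the lower unit (rings D, F, E).

**Route**

Step 1
Reactants: 1 4-(benzyloxy)-2-hydroxybenzaldehyde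
Product: 2 4-(benzyloxy)-5-bromo-2-hydroxybenzaldehyde
Conditions: N-bromosuccinimide (1.05 equiv), MeCN, 0 °C → rt, dark
Reagents that add atoms: N-bromosuccinimide, O=C1CCC(=O)N1Br
Why: Electrophilic aromatic bromination goes para to the free phenol and ortho to the benzyloxy group (C5), because the only other activated site, between the two oxygens, is more hindered.

Step 2
Reactants: 2 4-(benzyloxy)-5-bromo-2-hydroxybenzaldehyde
Product: 3 5-(benzyloxy)-4-bromo-2-(hydroxymethyl)phenol
Conditions: NaBH4, MeOH–THF, 0 °C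
Reagents that add atoms: none
Why: Borohydride reduction of the aldehyde gives the salicyl alcohol while the aryl bromide and the benzyl ether are inert.

Step 3
Reactants: 3 5-(benzyloxy)-4-bromo-2-(hydroxymethyl)phenol
Product: 4 7-(benzyloxy)-6-bromo-2,2-dimethyl-4H-1,3-benzodioxine
Conditions: 2,2-dimethoxypropane, pyridinium p-toluenesulfonate (cat.), acetone, rt
Reagents that add atoms: 2,2-dimethoxypropane, COC(C)(C)OC
Why: Acid-catalysed transacetalisation ties the phenol and the benzylic alcohol into an isopropylidene acetal, which masks both OH groups for the organolithium step and later serves as the latent o-quinone methide of ring F.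

Step 4
Reactants: 4 7-(benzyloxy)-6-bromo-2,2-dimethyl-4H-1,3-benzodioxine; 1 4-(benzyloxy)-2-hydroxybenzaldehyde
Product: 7 [4-(benzyloxy)-2-hydroxyphenyl][7-(benzyloxy)-2,2-dimethyl-4H-1,3-benzodioxin-6-yl]methanol (racemic carbinol), via aryllithium 5 (not isolated), via sodium phenolate 6 (not isolated)
Conditions: 4, n-BuLi (1.05 equiv), THF, −78 °C; then 6 (from 1, NaH, THF, 0 °C) added at −78 °C → −20 °C; H2O quench
Reagents that add atoms: none
Why: Bromine–lithium exchange followed by 1,2-addition of the aryllithium to the aldehyde (the phenol is deprotonated beforehand so that it cannot quench the aryllithium) makes the C4–C6′ bond, and the new carbinol centre is formed racemic because it is erased in step 7.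

Step 5
Reactants: 8 3,4-bis(benzyloxy)benzaldehyde; 9 (triphenylphosphoranylidene)acetaldehyde
Product: 10 (2E)-3-[3,4-bis(benzyloxy)phenyl]prop-2-enal
Conditions: 9 (1.05 equiv), toluene, 80 °C
Reagents that add atoms: none
Why: Wittig olefination with the stabilised formyl ylide gives the (E)-enal, and the near-stoichiometric amount of ylide limits a second homologation.

Step 6
Reactants: 10 (2E)-3-[3,4-bis(benzyloxy)phenyl]prop-2-enal
Product: 11 (E)-2-[3,4-bis(benzyloxy)phenyl]ethenyl formate
Conditions: 30% H2O2 (1.1 equiv), bis(2-nitrophenyl) diselenide (5 mol %), CH2Cl2, rt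
Reagents that add atoms: hydrogen peroxide, OO
Why: Baeyer–Villiger oxidation of the α,β-unsaturated aldehyde by the perseleninic acid formed in situ makes the alkenyl group migrate with retention, so the (E)-geometry of 10 is carried into the enol formate.

Step 7
Reactants: 7 [4-(benzyloxy)-2-hydroxyphenyl][7-(benzyloxy)-2,2-dimethyl-4H-1,3-benzodioxin-6-yl]methanol; 11 (E)-2-[3,4-bis(benzyloxy)phenyl]ethenyl formate (two molecules enter the product)
Product: 16 (2R,3S,4S)-7-(benzyloxy)-2-[3,4-bis(benzyloxy)phenyl]-4-{(2R,3S)-7-(benzyloxy)-2-[3,4-bis(benzyloxy)phenyl]-3-hydroxy-3,4-dihydro-2H-chromen-6-yl}-3,4-dihydro-2H-chromen-3-ol (hexabenzyl ether of 17; C4 is spatially as in 17 - the descriptor is S only because ring D now carries a benzyl ether), via upper o-quinone methide 12 (not isolated), via ring C monoadduct 13 (not isolated), via lower o-quinone methide 14 (not isolated), via bis-formate 15 (not isolated)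
Conditions: 11 (4 equiv), 3,3′-bis(2,4,6-triisopropylphenyl)-1,1′-binaphthyl-2,2′-diyl N-(trifluoromethylsulfonyl)phosphoramidate (10 mol %; whichever enantiomer delivers the 2R,3S,4S product), 5 Å molecular sieves, CHCl3, −20 °C → rt; then K2CO3 (cat.), MeOH–THF, rt
Reagents that add atoms: none
Why: Proposed new method: the acid turns the benzhydrol of 7 into o-quinone methide 12 and, after the first cycloaddition, opens the acetonide of 13 (loss of acetone) to o-quinone methide 14, each held as a chiral hydrogen-bonded ion pair; the formyloxy-bearing alkene carbon of 11 bonds to the methide carbon (this regiochemistry gives the p-alkoxybenzyl cation), the cation is capped by the formate carbonyl as a trans-1,3-dioxolan-2-ylium ion and the phenol oxygen opens it at C2 with inversion, which enforces 2,3-trans, while the endo approach of the (E)-alkene to the (E)-quinone methide gives 3,4-trans and the catalyst fixes the absolute sense at C2/C3/C4 and at C2′/C3′, so that rings C and F and all five stereocentres arise in one operation before carbonate methanolysis removes both formates; closest known reaction type: chiral N-triflylphosphoramide-catalysed [4+2] cycloaddition of in situ generated o-quinone methides with styrenes to 2,4-cis-chromans, together with the dioxolanylium ring closure of orthoformate-based flavan-3-ol syntheses.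

Step 8
Reactants: 16 hexabenzyl ether of the target (name as in step 7)
Product: 17 (2R,3S,4R)-2-(3,4-dihydroxyphenyl)-4-[(2R,3S)-2-(3,4-dihydroxyphenyl)-3,7-dihydroxy-3,4-dihydro-2H-chromen-6-yl]-3,4-dihydro-2H-chromene-3,7-diol (CNP0187520.3)
Conditions: H2 (1 atm), Pd(OH)2 on carbon, THF–MeOH, rt, degassed solvents
Reagents that add atoms: none
Why: Hydrogenolysis of the six benzyl ethers (O-debenzylation) under neutral conditions leaves the five stereocentres, the benzylic C2–O1 bonds and the C4–aryl bond untouched.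

**Compound list**
1 | 4-(benzyloxy)-2-hydroxybenzaldehyde | O=Cc1ccc(OCc2ccccc2)cc1O | starting material
2 | 4-(benzyloxy)-5-bromo-2-hydroxybenzaldehyde | O=Cc1cc(Br)c(OCc2ccccc2)cc1O | intermediate
3 | 5-(benzyloxy)-4-bromo-2-(hydroxymethyl)phenol | OCc1cc(Br)c(OCc2ccccc2)cc1O | intermediate
4 | 7-(benzyloxy)-6-bromo-2,2-dimethyl-4H-1,3-benzodioxine | CC1(C)OCc2cc(Br)c(OCc3ccccc3)cc2O1 | intermediate
5 | [7-(benzyloxy)-2,2-dimethyl-4H-1,3-benzodioxin-6-yl]lithium | [Li]c1cc2COC(C)(C)Oc2cc1OCc1ccccc1 | intermediate (not isolated)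
6 | sodium 5-(benzyloxy)-2-formylphenolate | [Na+].[O-]c1cc(OCc2ccccc2)ccc1C=O | intermediate (not isolated)
7 | [4-(benzyloxy)-2-hydroxyphenyl][7-(benzyloxy)-2,2-dimethyl-4H-1,3-benzodioxin-6-yl]methanol, racemic | OC(c1ccc(OCc2ccccc2)cc1O)c1cc2COC(C)(C)Oc2cc1OCc1ccccc1 | intermediate
8 | 3,4-bis(benzyloxy)benzaldehyde | O=Cc1ccc(OCc2ccccc2)c(OCc2ccccc2)c1 | starting material
9 | (triphenylphosphoranylidene)acetaldehyde | O=CC=P(c1ccccc1)(c1ccccc1)c1ccccc1 | starting material
10 | (2E)-3-[3,4-bis(benzyloxy)phenyl]prop-2-enal | O=C/C=C/c1ccc(OCc2ccccc2)c(OCc2ccccc2)c1 | intermediate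
11 | (E)-2-[3,4-bis(benzyloxy)phenyl]ethenyl formate | O=CO/C=C/c1ccc(OCc2ccccc2)c(OCc2ccccc2)c1 | intermediate
12 | (6E)-3-(benzyloxy)-6-{[7-(benzyloxy)-2,2-dimethyl-4H-1,3-benzodioxin-6-yl]methylidene}cyclohexa-2,4-dien-1-one | O=C1C=C(OCc2ccccc2)C=C/C1=C\c1cc2COC(C)(C)Oc2cc1OCc1ccccc1 | intermediate (not isolated)
13 | (2R,3S,4S)-7-(benzyloxy)-4-[7-(benzyloxy)-2,2-dimethyl-4H-1,3-benzodioxin-6-yl]-2-[3,4-bis(benzyloxy)phenyl]-3,4-dihydro-2H-chromen-3-yl formate | c1ccccc1COc1ccc2c(c1)O[C@H](c1ccc(OCc3ccccc3)c(OCc3ccccc3)c1)[C@@H](OC=O)[C@@H]2c1cc2COC(C)(C)Oc2cc1OCc1ccccc1 | intermediate (not isolated)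
14 | (2R,3S,4S)-7-(benzyloxy)-4-[6-(benzyloxy)-3-methylidene-4-oxocyclohexa-1,5-dien-1-yl]-2-[3,4-bis(benzyloxy)phenyl]-3,4-dihydro-2H-chromen-3-yl formate | c1ccccc1COc1ccc2c(c1)O[C@H](c1ccc(OCc3ccccc3)c(OCc3ccccc3)c1)[C@@H](OC=O)[C@@H]2C1=CC(=C)C(=O)C=C1OCc1ccccc1 | intermediate (not isolated)
15 | (2R,3S,4S)-7-(benzyloxy)-2-[3,4-bis(benzyloxy)phenyl]-4-{(2R,3S)-7-(benzyloxy)-2-[3,4-bis(benzyloxy)phenyl]-3-(formyloxy)-3,4-dihydro-2H-chromen-6-yl}-3,4-dihydro-2H-chromen-3-yl formate | c1ccccc1COc1ccc2c(c1)O[C@H](c1ccc(OCc3ccccc3)c(OCc3ccccc3)c1)[C@@H](OC=O)[C@@H]2c1cc2c(cc1OCc1ccccc1)O[C@H](c1ccc(OCc3ccccc3)c(OCc3ccccc3)c1)[C@@H](OC=O)C2 | intermediate (not isolated)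
16 | (2R,3S,4S)-7-(benzyloxy)-2-[3,4-bis(benzyloxy)phenyl]-4-{(2R,3S)-7-(benzyloxy)-2-[3,4-bis(benzyloxy)phenyl]-3-hydroxy-3,4-dihydro-2H-chromen-6-yl}-3,4-dihydro-2H-chromen-3-ol | c1ccccc1COc1ccc2c(c1)O[C@H](c1ccc(OCc3ccccc3)c(OCc3ccccc3)c1)[C@@H](O)[C@@H]2c1cc2c(cc1OCc1ccccc1)O[C@H](c1ccc(OCc3ccccc3)c(OCc3ccccc3)c1)[C@@H](O)C2 | intermediate
17 | (2R,3S,4R)-2-(3,4-dihydroxyphenyl)-4-[(2R,3S)-2-(3,4-dihydroxyphenyl)-3,7-dihydroxy-3,4-dihydro-2H-chromen-6-yl]-3,4-dihydro-2H-chromene-3,7-diol | Oc1ccc2c(c1)O[C@H](c1ccc(O)c(O)c1)[C@@H](O)[C@@H]2c1cc2c(cc1O)O[C@H](c1ccc(O)c(O)c1)[C@@H](O)C2 | target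

**Step count and risks**

Total: 8 steps. Longest linear sequence: 6 steps (1, 2, 3, 4, 7, 8); steps 5 and 6 make the second reactant of step 7.

Step 7 (double cycloaddition) is the most likely to fail. The risks are attack through the wrong alkene carbon of 11, a stepwise first bond that erodes 3,4-trans, and weak face control at quinone methide 14, which has no substituent on its methide carbon. The fallback runs from 7 back to 16 and moves the C2/C3 stereocentres from the cycloaddition to an asymmetric hydroboration. Aldehyde 8 is converted with dimethyl (1-diazo-2-oxopropyl)phosphonate and K2CO3 in MeOH into 4-ethynyl-1,2-bis(benzyloxy)benzene F1. Compound 7 and F1 (3 equiv) with (R)-3,3′-bis(2,4,6-triisopropylphenyl)-1,1′-binaphthyl-2,2′-diyl N-(trifluoromethylsulfonyl)phosphoramidate undergo the [4+2] of both quinone methides with the alkyne (terminal carbon to the methide carbon, aryl-bearing carbon to oxygen, no regiochemical ambiguity). This gives (4S)-7-(benzyloxy)-2-[3,4-bis(benzyloxy)phenyl]-4-{7-(benzyloxy)-2-[3,4-bis(benzyloxy)phenyl]-4H-chromen-6-yl}-4H-chromene F2, in which the acid has to set C4 only, on the diaryl quinone methide 12 for which such acids are best suited. Double hydroboration of the two enol ether double bonds with monoisopinocampheylborane made from (+)-α-pinene, then NaBO3, adds H to C2 and OH to C3 on one face (2,3-trans). The addition is anti to the C4 aryl group in ring C and under reagent control in ring F (as for 1-arylcycloalkenes), and gives 16.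

Step 6 (Baeyer–Villiger) is the second risk: the electron-rich enol formate can be epoxidised by excess oxidant, and 11 may hydrolyse on purification. The fallback runs from 8 back to 16 and carries the C3 oxygen as silicon. Methylenation of 8 (Ph3P=CH2, THF) gives 4-ethenyl-1,2-bis(benzyloxy)benzene F3. Silylative coupling of F3 with benzyl(dimethyl)vinylsilane, catalysed by RuHCl(CO)(PPh3)3, gives benzyl{(E)-2-[3,4-bis(benzyloxy)phenyl]ethenyl}dimethylsilane F4. F4 takes the place of 11 in the cycloaddition of step 7; both the aryl group and the β-silicon effect direct the silicon-bearing carbon to the methide carbon, and anti ring closure on the β-silyl cation keeps 2,3-trans. The product is the 3,3′-bis[benzyl(dimethyl)silyl] analogue of 16 (silicon in place of each 3-hydroxyl, same configuration) F5. Tamao–Fleming oxidation (Bu4NF, THF; then H2O2, KHCO3, MeOH) converts both C–Si bonds into C–OH with retention and gives 16.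

Step 4 (aryllithium addition) is the third risk: aryllithium 5 may be quenched by the phenolate salt or add sluggishly to the deactivated aldehyde, and 7 is acid-sensitive. The fallback runs from 4 back to 7 and reverses the polarity, so that the C4–C4a bond is made in place of the C4–C6′ bond. Bromine–lithium exchange on 4 and a DMF quench give 7-(benzyloxy)-2,2-dimethyl-4H-1,3-benzodioxine-6-carbaldehyde F6. 3-(Benzyloxy)phenol and EtMgBr give bromomagnesium 3-(benzyloxy)phenolate F7. In toluene F7 adds to F6 through a six-membered magnesium chelate, only at the less hindered position ortho to the phenolate oxygen (para to the benzyloxy group), and gives 7 after neutral work-up.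

**Further compounds**
F1 | step 7 | 4-ethynyl-1,2-bis(benzyloxy)benzene | C#Cc1ccc(OCc2ccccc2)c(OCc2ccccc2)c1
F2 | step 7 | (4S)-7-(benzyloxy)-2-[3,4-bis(benzyloxy)phenyl]-4-{7-(benzyloxy)-2-[3,4-bis(benzyloxy)phenyl]-4H-chromen-6-yl}-4H-chromene | c1ccccc1COc1ccc2c(c1)OC(c1ccc(OCc3ccccc3)c(OCc3ccccc3)c1)=C[C@@H]2c1cc2c(cc1OCc1ccccc1)OC(c1ccc(OCc3ccccc3)c(OCc3ccccc3)c1)=CC2
F3 | step 6 | 4-ethenyl-1,2-bis(benzyloxy)benzene | C=Cc1ccc(OCc2ccccc2)c(OCc2ccccc2)c1
F4 | step 6 | benzyl{(E)-2-[3,4-bis(benzyloxy)phenyl]ethenyl}dimethylsilane | C[Si](C)(Cc1ccccc1)/C=C/c1ccc(OCc2ccccc2)c(OCc2ccccc2)c1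
F5 | step 6 | (2R,3S,4S)-7-(benzyloxy)-3-[benzyl(dimethyl)silyl]-2-[3,4-bis(benzyloxy)phenyl]-4-{(2R,3S)-7-(benzyloxy)-3-[benzyl(dimethyl)silyl]-2-[3,4-bis(benzyloxy)phenyl]-3,4-dihydro-2H-chromen-6-yl}-3,4-dihydro-2H-chromene | c1ccccc1COc1ccc2c(c1)O[C@H](c1ccc(OCc3ccccc3)c(OCc3ccccc3)c1)[C@@H]([Si](C)(C)Cc1ccccc1)[C@@H]2c1cc2c(cc1OCc1ccccc1)O[C@H](c1ccc(OCc3ccccc3)c(OCc3ccccc3)c1)[C@@H]([Si](C)(C)Cc1ccccc1)C2
F6 | step 4 | 7-(benzyloxy)-2,2-dimethyl-4H-1,3-benzodioxine-6-carbaldehyde | O=Cc1cc2COC(C)(C)Oc2cc1OCc1ccccc1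
F7 | step 4 | bromomagnesium 3-(benzyloxy)phenolate | Br[Mg]Oc1cccc(OCc2ccccc2)c1
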